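## Structural features

Briarane numbering is used for the target and for every intermediate (C15 = CH3 on C1, C16 = ester carbon on C5, C18 = CH3 on C17, C19 = lactone C=O, C20 = CH3 on C11; α = face of H-10, β = face of Me-15). Cyclohexane ring A (C1, C10–C14) is trans-fused through C1–C10 to a ten-membered carbocycle (C1–C10). A γ-lactone (O, C7, C8, C17, C19) is fused trans on the C7–C8 bond of that ring. All ten stereocentres are contiguous (C14–C1–C2, C1–C10–C11–C12, C10–C9–C8–C7 and C17); C1 is an all-carbon quaternary centre between two acetoxy carbons and C8 is a tertiary carbinol between C7–O and C9–O. H-10, H-11, O-12, O-14, O-8 and O-9 lie on the α face, and Me-15, Me-20 and C17 on the β face. C5=C6 carries CO2Me trans to C7 (E by CIP), so the ring bonds C4 and C7 are cis, as in a cyclohexene. Fragile groups are the four secondary acetates beside a free tertiary alcohol, the β-hydroxy-γ-lactone (retro-aldol, dehydration, epimerisable C17) and the γ-acyloxy enoate. The real difficulty is the ten-membered ring: a direct closure must join two ends between the fully substituted C1 and C8 against transannular strain, and the stereocentres would have to be set on open chains or a floppy ring. The key step exploits the fact that C2 and C7 both carry oxygen and face each other 1,6 across this ring, joined by two four-atom bridges (C3–C6 and C8, C9, C10, C1). The ring is therefore a masked cyclodecane-1,6-dione, the cleavage product of a C2=C7 double bond shared by six-membered rings B (C1, C2, C7–C10) and C (C2–C7) of a hydrophenanthrene.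

## Logic of the disconnections

**33 ⇒ 30.** The acetate C–O bonds at O2, O12 and O14 and the C2–H bond are cut. Acetates do not survive the strong bases used earlier, so O12/O14 travel as one acetal and C2 as a ketone. The gain is a single protecting group for ring A. The forward steps must reduce a neopentyl ketone to 2R and acylate three secondary alcohols beside the tertiary 8-OH.

**30 ⇒ 28.** The lactone bond O7–C19 and the C7–H bond are cut. The lactone closes by itself once C7 carries OH, and C17 is the thermodynamic epimer in the lactone. The gain is that C7 and C17 are removed as problems of the precursor. The forward step must attack the C7 ketone selectively and on one face in the presence of the C2 ketone.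

**28 ⇒ 26 (key).** C2 and C7 are reconnected as C2=C7. Both carbonyl groups of 28 vanish and the ten-membered ring collapses into two six-membered rings, so a medium-ring problem becomes a rigid tricycle. The forward step must cleave the tetrasubstituted alkene and spare C5=C6. In one sentence: ozonolysis of the ring-fusion alkene C2=C7 of 26 opens rings B and C into the ten-membered ring.

**26 ⇒ 24.** The C8–O and C9–O bonds are cut together (and the O9 acetate). Both oxygens are α and cis, which is the signature of a syn dihydroxylation from the face opposite Me-15. A nucleophile added to a C8 ketone would come from that same α face and give the wrong C8. The gain is two stereocentres in one step. The forward step needs site selectivity among three alkenes.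

**24 ⇒ 21 + 22.** C8–C17 is cut. This attaches the three-carbon lactone arm to an sp2 carbon regiospecifically. The forward step is a cross-coupling at a hindered enol triflate.

**21 ⇒ 19.** C5–C16 is cut (carbonylation), and both enol triflates go back to ketones. The gain is that ester and side chain are both replaced by carbonyl groups. The forward steps need regiodefined double enolisation and discrimination between two triflates.

**19 ⇒ 14.** Ring C goes back to an anisole (two C–H bonds at C3 and C6, enol ether O–CH3), and C8=O goes back to a benzylic CH2. The arene masks C2=C7 and the C5 ketone during all ring A chemistry. The forward step is a Birch reduction that keeps a benzylic oxygen.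

**14 ⇒ 9.** C10–H, C11–H, C12–H and C14–O are cut. Four stereocentres of ring A are removed and an enone is left. All but C12–H must be delivered from the α face in the forward direction.

**9 ⇒ 3 + 5.** C1–C14 and C10=C11 are cut (Robinson annulation). Ring A and the quaternary centre go back to a tetralone. The forward Michael step must set C1 absolutely, using 4.

**3 ⇒ 1.** C1–C15 is cut, which leads to a commercial tetralone.

## Other disconnections considered

Alternative 1: this is the first plan that comes to mind. C5=C6 is cut. Ring A is made first, both arms are attached, and the seco-diene A1 is closed by ring-closing metathesis. The closure would have to join a 1,1-disubstituted acrylate with a vinyl group next to an acyloxy carbon, both reluctant metathesis partners. The ring formed is a strained ten-membered one hemmed in by C1 and C8, so oligomerisation should compete and nothing fixes the alkene geometry. All ten stereocentres must be set beforehand on freely rotating arms. The chosen plan never forms the medium ring in a bond-forming step and takes the geometry from a cyclohexadiene.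

Alternative 2: C1–C10 is cut, as in the presumed origin of briaranes from cembranes. A 14-membered epoxy enone A2 would be opened at C1 (Ti(III) radical or Lewis acid) and stitched across to C10. From C1 the enone carbon C10 and the enoate carbon C6 are reached through equivalent six-membered endo transition states, and both are acceptor β-carbons, so no structural element decides between them. C1 is planar in the reactive intermediate, and its relation to C2, C14 and C10 rests only on the macrocycle conformation. In the cationic variant the acyloxy groups at C14 and C9 deactivate both partners and a semipinacol shift from C14 is open. A2 also needs the C7–C8–C9/C17 array from acyclic control plus a macrocyclisation, so it is not shorter.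

Alternative 3: C4–C5 is cut while C2–C7 is reconnected, giving an anionic oxy-Cope rearrangement of the divinyl carbinol A3 to the cyclodecenone A4. It shares the idea of a temporary C2–C7 bond. However, it delivers C6=C7 with an sp3 C5, so C7–O, C8, C9 and C17 would all have to be introduced afterwards on the flexible ring. The alkoxide must coexist with an acrylate acceptor, vinyl addition to the neopentyl C2 ketone is demanding, and the chair or boat course decides the alkene geometry. The chosen plan sets C8 and C9 on the rigid tricycle and needs no alkene transposition.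

Key step: step 18

Assumption: the facial sense of auxiliary 4 in step 2 is assigned by analogy with the corresponding imine of 2-methylcyclohexanone; if the tetralone imine reacted on the other face, the antipode of 4 would be used. C8 in 16–18 is drawn as the expected epimer and is destroyed in step 12.

## Steps

Step 1
Reactants: 1 6-methoxy-2-tetralone
Product: 3 rac-6-methoxy-1-methyl-2-tetralone, via pyrrolidine enamine 2 (not isolated)
Conditions: pyrrolidine, toluene, reflux (Dean–Stark); MeI, dioxane, reflux; aq. AcOH/NaOAc, rt
Reagents that add atoms: iodomethane (CI); water (O)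
Why: Stork enamine alkylation: 2 is the styrene-conjugated enamine, so carbon alkylation can only occur at benzylic C1, and the hindered iminium salt resists a second alkylation before hydrolysis returns the C10 ketone. The new centre is racemic, which is harmless because it is planarised again in step 2.

Step 2
Reactants: 3 rac-6-methoxy-1-methyl-2-tetralone; 4 (R)-1-phenylethylamine; 5 pent-1-en-3-one
Product: 8 (R)-6-methoxy-1-methyl-1-(3-oxopentyl)-2-tetralone, via chiral imine 6 (not isolated), via Michael adduct imine 7 (not isolated)
Conditions: 4, TsOH (cat.), toluene, reflux (Dean–Stark); 5, THF, rt; 20% aq. AcOH, rt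
Reagents that add atoms: water (O)
Why: Michael addition of a chiral imine through its more substituted secondary enamine tautomer (aza-ene-type, chair-like transition state with internal N–H transfer), a known route to quaternary α-carbons from racemic α-substituted ketones. Both enantiomers of 3 converge on one planar enamine and the phenylethyl group blocks one face, so C1–C14 forms on the other and sets C1 (Me-15 β), the only stereocentre not relayed from the substrate.

Step 3
Reactants: 8 (R)-6-methoxy-1-methyl-1-(3-oxopentyl)-2-tetralone
Product: 9 (4aS)-7-methoxy-1,4a-dimethyl-4,4a,9,10-tetrahydrophenanthren-2(3H)-one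
Conditions: NaOMe, MeOH, reflux
Reagents that add atoms: none
Why: Intramolecular aldol condensation (second half of a Robinson annulation): the C11 enolate closes ring A on the C10 ketone and dehydration gives the tetrasubstituted C10=C11 enone, while the bridged ketol from attack of C9 on C12 is reversible. C1 has no α-hydrogen and cannot epimerise.

Step 4
Reactants: 9 tricyclic enone
Product: 10 cross-conjugated dienone (12-one with C10=C11 and C13=C14)
Conditions: DDQ, dioxane, reflux
Reagents that add atoms: none
Why: DDQ dehydrogenation of a 4-en-3-one-type enone through its C13 enol gives the cross-conjugated dienone, as in the steroid 1,4-dien-3-one series.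

Step 5
Reactants: 10 cross-conjugated dienone
Product: 11 13α,14α-epoxy enone
Conditions: 30% H2O2, NaOH, MeOH, 0 °C
Reagents that add atoms: hydrogen peroxide (OO)
Why: Weitz–Scheffer epoxidation: hydroperoxide adds only to the disubstituted C13=C14, because the tetrasubstituted C10=C11 is inert to conjugate addition. Attack at C14 comes from the α face opposite axial Me-15, which sets C14–O.

Step 6
Reactants: 11 13α,14α-epoxy enone
Product: 12 12α,14α-diol with C10=C11
Conditions: LiAlH4, THF, 0 °C to reflux; Fieser work-up
Reagents that add atoms: none
Why: Hydride reduction: the C12 ketone should be attacked from the β face, anti to the neighbouring epoxide oxygen (the usual cis-epoxy alcohol outcome of 2,3-epoxycyclohexanones), giving 12α-OH. The epoxide then opens trans-diaxially (Fürst–Plattner rule) at C13, since C14 is neopentyl and its β face is blocked by Me-15, which leaves 14α-OH.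

Step 7
Reactants: 12 12α,14α-diol with C10=C11
Product: 13 saturated 12α,14α-diol (H-10 α and Me-20 β)
Conditions: [Ir(cod)(PCy3)(py)]PF6 (cat.), H2 (50 bar), CH2Cl2, rt
Reagents that add atoms: none
Why: Hydroxyl-directed hydrogenation with Crabtree's catalyst: iridium binds the allylic 12α-OH (and the homoallylic 14α-OH) and delivers both hydrogens to the α face of the tetrasubstituted alkene, the face that is also free of Me-15. Syn addition sets C10 (trans ring fusion) and C11 (axial β methyl, not accessible by equilibration) in one event.

Step 8
Reactants: 13 saturated 12α,14α-diol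
Product: 14 12,14-O-isopropylidene acetal
Conditions: 2,2-dimethoxypropane, PPTS (cat.), CH2Cl2, rt
Reagents that add atoms: 2,2-dimethoxypropane (COC(C)(C)OC)
Why: Acetal formation: the syn-diaxial 1,3-diol is pre-organised for a 1,3-dioxane. The acetal tolerates Cr(VI)/peroxide, hydride, Li/NH3, amide bases, Pd(0), OsO4 and ozone.

Step 9
Reactants: 14 12,14-O-isopropylidene acetal
Product: 15 8-ketone (aryl ketone)
Conditions: CrO3 (cat.), t-BuOOH, CH2Cl2, rt
Reagents that add atoms: tert-butyl hydroperoxide (CC(C)(C)OO)
Why: Chromium-catalysed benzylic oxidation, the standard entry to 7-oxo compounds in the related podocarpane series. C8 is the only benzylic CH2, because the other benzylic carbon C1 is quaternary.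

Step 10
Reactants: 15 8-ketone
Product: 16 8β-alcohol (benzylic alcohol)
Conditions: NaBH4, MeOH/THF, 0 °C
Reagents that add atoms: none
Why: Borohydride reduction, expected from the α face opposite Me-15. The configuration is of no consequence, and the step only turns the carbonyl group into a form that can pass the dissolving-metal step as an alkoxide.

Step 11
Reactants: 16 8β-alcohol
Product: 18 5-oxo-8β-hydroxy compound with C2=C7, via dihydroanisole 17 (not isolated)
Conditions: Li, NH3(l)/THF, t-BuOH, −78 to −33 °C; isoprene, then NH4Cl; crude 17: (CO2H)2, THF/H2O, rt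
Reagents that add atoms: water (O)
Why: Birch reduction followed by mild enol ether hydrolysis: the methoxy carbon and both alkyl-bearing carbons stay sp2, so protonation occurs at C3 and C6 and leaves C2=C7 as the tetrasubstituted ring-fusion alkene, as with 6-methoxytetralin. The benzylic oxygen travels as its lithium alkoxide, which is not a leaving group and is not protonated by t-BuOH, and the excess metal is destroyed before NH4Cl is added. Oxalic acid cleaves the enol ether without moving the β,γ double bond or opening the acetal.

Step 12
Reactants: 18 5-oxo-8β-hydroxy compound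
Product: 19 5,8-dione (C8 enone conjugated to C2=C7)
Conditions: MnO2, CH2Cl2, rt
Reagents that add atoms: none
Why: Allylic alcohol oxidation with MnO2; 8-OH is the only free hydroxyl group. The neutral conditions leave the β,γ-unsaturated C5 ketone in place.

Step 13
Reactants: 19 5,8-dione
Product: 20 bis(enol triflate) C5(OTf)=C6–C7(=C2)–C8(OTf)=C9
Conditions: KHMDS (2.3 equiv), THF, −78 °C; PhNTf2, −78 to 0 °C
Reagents that add atoms: N-phenylbis(trifluoromethanesulfonimide) (O=S(=O)(N(c1ccccc1)S(=O)(=O)C(F)(F)F)C(F)(F)F)
Why: Double enolisation and O-sulfonylation (enol triflate formation): the first equivalent removes the doubly activated H-6 (α to C5=O and allylic to C2=C7) and gives the linear dienolate. The second can then only take the α′ proton at C9, because H-3 is now allylic to an electron-rich dienolate.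

Step 14
Reactants: 20 bis(enol triflate)
Product: 21 methyl dienoate with C8 enol triflate
Conditions: Pd(OAc)2/PPh3 (cat.), CO (1 atm), MeOH, Et3N, DMF, rt, stopped after one triflate has reacted
Reagents that add atoms: carbon monoxide ([C-]#[O+]); methanol (CO)
Why: Palladium-catalysed methoxycarbonylation of an enol triflate installs C16. Oxidative addition should prefer C5–OTf, flanked only by CH2 and CH, over C8–OTf, which sits next to the fully substituted C7.

Step 15
Reactants: 21 methyl dienoate with C8 enol triflate; 22 methyl 2-bromopropanoate
Product: 24 tetraene diester (C8 bears CH(CH3)CO2CH3; C17 epimers), via Reformatsky reagent 23 (not isolated)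
Conditions: 22, Zn dust (TMSCl-activated), THF, rt; then 21, Pd(dba)2/Q-Phos (cat.), THF, rt to 40 °C
Reagents that add atoms: none
Why: Negishi-type cross-coupling of a Reformatsky reagent with an alkenyl triflate forms C8–C17 regiospecifically at the sp2 carbon. The neutral conditions should not move C8=C9 into conjugation with the new ester, and C17 is left unset here and fixed in step 19.

Step 16
Reactants: 24 tetraene diester
Product: 25 8α,9α-diol
Conditions: OsO4 (cat.), NMO, acetone/H2O, 0 °C to rt
Reagents that add atoms: N-methylmorpholine N-oxide (C[N+]1([O-])CCOCC1); water (O)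
Why: Upjohn dihydroxylation: C8=C9 is the only alkene that is neither tetrasubstituted (C2=C7) nor deactivated by an ester (C5=C6). OsO4 adds from the α face because pseudo-axial Me-15 stands 1,3 to C9 on the β face. Syn addition sets C8 (OH α, C17 β) and C9 (OH α) together.

Step 17
Reactants: 25 8α,9α-diol
Product: 26 9-acetate (free tertiary allylic 8-OH)
Conditions: Ac2O, pyridine, DMAP (cat.), CH2Cl2, 0 °C, directly after step 16
Reagents that add atoms: acetic anhydride (CC(=O)OC(C)=O)
Why: Selective acylation of the secondary equatorial 9-OH; the tertiary axial 8-OH is too hindered. Prompt acylation also prevents 9-OH from lactonising onto C19.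

Step 18
Reactants: 26 9-acetate (hydrophenanthrene dienoate)
Product: 28 ten-membered 2,7-dione, via methoxy hydroperoxide 27 (not isolated)
Conditions: O3, CH2Cl2/MeOH, NaHCO3, Sudan Red 7B, −78 °C; Me2S, −78 °C to rt
Reagents that add atoms: ozone ([O-][O+]=O)
Why: Ozonolysis (Criegee mechanism): ozone adds as an electrophilic 1,3-dipole to C2=C7; the primary ozonide cleaves to the C7 ketone and the C2 carbonyl oxide (the oxide forms on the carbon with only alkyl neighbours, the ketone on the carbon bearing the acceptor-substituted vinyl group and the carbinol), methanol traps the oxide as 27 and Me2S reduces it to 28. The closest known reaction type is the ozonolysis of Δ9(10)-octalins and related ring-fusion alkenes to cyclodecane-1,6-diones. No ring is closed by bond formation: the ten-membered ring arises when the bond shared by six-membered rings B and C is cut, so neither the entropy nor the transannular strain of a medium-ring cyclisation appears in a bond-forming transition state. No stereocentre is created or touched; C1, C8, C9 and C10, set on the rigid tricycle, are carried over unchanged, and the C5=C6 geometry (C4 and C7 cis, E by CIP) is inherited from cyclohexadiene ring C and cannot be formed wrongly. The step needs chemoselectivity between two alkenes: C2=C7 carries four carbon substituents and is the remote γ,δ bond of the dienoate, whereas C5=C6 is directly deactivated by CO2Me, and the indicator dye marks the end point. NaHCO3 keeps the tertiary allylic alcohol from ionising, and the neutral reductive work-up at low temperature avoids transannular aldol addition of C3 to C7. The two carbonyl groups appear exactly at the oxygenated carbons C2 and C7.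

Step 19
Reactants: 28 ten-membered 2,7-dione
Product: 30 2-oxo 19,7-lactone (7S and 17R), via 7-hydroxy ester 29 (not isolated)
Conditions: NaBH4, CeCl3·7H2O, MeOH, −78 °C; aq. work-up; DBU, toluene, 50 °C
Reagents that add atoms: none
Why: Luche reduction, lactonisation and base equilibration: Ce(III) favours 1,2-addition to the ene-keto ester and chelates O7 and O8, so that C9 and the ring body cover one carbonyl face and hydride should arrive from the peripheral face next to C17, giving 7S, while the neopentyl C2 ketone is not attacked at −78 °C. The 7-alkoxide closes the γ-lactone on C19, and DBU equilibrates C17 to the more stable epimer with Me-18 trans to C9. H-7 is held in the nodal plane of the enoate by A(1,3) strain with C4 and should not be removed.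

Step 20
Reactants: 30 2-oxo 19,7-lactone
Product: 31 (2R)-alcohol
Conditions: (S)-Me-CBS, BH3·SMe2, toluene/THF, −20 °C; MeOH quench
Reagents that add atoms: none
Why: Corey–Bakshi–Shibata reduction: the ketone has one quaternary neighbour (C1) and one CH2 neighbour (C3), the size difference the catalyst reads best, and the (S)-catalyst should give 2R by the acetophenone mnemonic. Lactone, enoate and acetate are not reduced by borane at this temperature, and 8-OH only consumes one hydride.

Step 21
Reactants: 31 (2R)-alcohol
Product: 32 2,8,12,14-tetraol 9-acetate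
Conditions: AcOH/H2O (4:1), 40 °C
Reagents that add atoms: none
Why: Acid hydrolysis of the strained acetal of a diaxial diol. 8-OH is no longer allylic, and the esters tolerate aqueous acetic acid.

Step 22
Reactants: 32 2,8,12,14-tetraol 9-acetate
Product: 33 CNP0230222.1 (target)
Conditions: Ac2O, pyridine, DMAP (cat.), CH2Cl2, rt
Reagents that add atoms: acetic anhydride (CC(=O)OC(C)=O)
Why: Acetylation of the three secondary alcohols at C2, C12 and C14. The tertiary 8-OH, flanked by C7, C9 and C17, should remain free under these conditions.

## Compound list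

1 | 6-methoxy-2-tetralone | COc1ccc2c(c1)CCC(=O)C2 | starting material
2 | 1-(6-methoxy-3,4-dihydronaphthalen-2-yl)pyrrolidine | COc1ccc2c(c1)CCC(=C2)N1CCCC1 | intermediate
3 | rac-6-methoxy-1-methyl-2-tetralone | COc1ccc2c(c1)CCC(=O)C2C | intermediate
4 | (R)-1-phenylethylamine | C[C@@H](N)c1ccccc1 | starting material
5 | pent-1-en-3-one | C=CC(=O)CC | starting material
6 | N-[(R)-1-phenylethyl]imine of 3 | COc1ccc2c(c1)CCC(=N[C@H](C)c1ccccc1)C2C | intermediate
7 | N-[(R)-1-phenylethyl]imine of 8 | COc1ccc2c(c1)CCC(=N[C@H](C)c1ccccc1)[C@]2(C)CCC(=O)CC | intermediate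
8 | (R)-6-methoxy-1-methyl-1-(3-oxopentyl)-2-tetralone | COc1ccc2c(c1)CCC(=O)[C@]2(C)CCC(=O)CC | intermediate
9 | (4aS)-7-methoxy-1,4a-dimethyl-4,4a,9,10-tetrahydrophenanthren-2(3H)-one | COc1ccc2c(c1)CCC1=C(C)C(=O)CC[C@]21C | intermediate
10 | (4aS)-7-methoxy-1,4a-dimethyl-9,10-dihydrophenanthren-2(4aH)-one | COc1ccc2c(c1)CCC1=C(C)C(=O)C=C[C@]21C | intermediate
11 | 13α,14α-epoxide of 10 | COc1ccc2c(c1)CCC1=C(C)C(=O)[C@@H]3O[C@@H]3[C@]21C | intermediate
12 | 12α,14α-diol with C10=C11 | COc1ccc2c(c1)CCC1=C(C)[C@H](O)C[C@H](O)[C@]21C | intermediate
13 | 10α-H, 11β-methyl 12α,14α-diol | COc1ccc2c(c1)CC[C@H]1[C@@H](C)[C@H](O)C[C@H](O)[C@]21C | intermediate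
14 | 12,14-O-isopropylidene acetal of 13 | COc1ccc2c(c1)CC[C@H]1[C@@H](C)[C@H]3C[C@H](OC(C)(C)O3)[C@]21C | intermediate
15 | 8-ketone of 14 | COc1ccc2c(c1)C(=O)C[C@H]1[C@@H](C)[C@H]3C[C@H](OC(C)(C)O3)[C@]21C | intermediate
16 | 8β-alcohol | COc1ccc2c(c1)[C@@H](O)C[C@H]1[C@@H](C)[C@H]3C[C@H](OC(C)(C)O3)[C@]21C | intermediate
17 | 3,6-dihydroanisole (C4=C5(OMe), C2=C7) | COC1=CCC2=C(C1)[C@@H](O)C[C@H]1[C@@H](C)[C@H]3C[C@H](OC(C)(C)O3)[C@]21C | intermediate
18 | 5-oxo-8β-hydroxy compound with C2=C7 | O=C1CCC2=C(C1)[C@@H](O)C[C@H]1[C@@H](C)[C@H]3C[C@H](OC(C)(C)O3)[C@]21C | intermediate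
19 | 5,8-dione with C2=C7 | O=C1CCC2=C(C1)C(=O)C[C@H]1[C@@H](C)[C@H]3C[C@H](OC(C)(C)O3)[C@]21C | intermediate
20 | 5,8-bis(enol triflate) | C1CC2=C(C=C1OS(=O)(=O)C(F)(F)F)C(OS(=O)(=O)C(F)(F)F)=C[C@H]1[C@@H](C)[C@H]3C[C@H](OC(C)(C)O3)[C@]21C | intermediate
21 | C5 methyl ester, C8 enol triflate | C1CC2=C(C=C1C(=O)OC)C(OS(=O)(=O)C(F)(F)F)=C[C@H]1[C@@H](C)[C@H]3C[C@H](OC(C)(C)O3)[C@]21C | intermediate
22 | methyl 2-bromopropanoate | CC(Br)C(=O)OC | starting material
23 | bromo(1-methoxy-1-oxopropan-2-yl)zinc | COC(=O)C(C)[Zn]Br | intermediate
24 | tetraene diester (C17 epimers) | C1CC2=C(C=C1C(=O)OC)C(C(C)C(=O)OC)=C[C@H]1[C@@H](C)[C@H]3C[C@H](OC(C)(C)O3)[C@]21C | intermediate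
25 | 8α,9α-diol (C17 epimers) | C1CC2=C(C=C1C(=O)OC)[C@@](O)(C(C)C(=O)OC)[C@H](O)[C@H]1[C@@H](C)[C@H]3C[C@H](OC(C)(C)O3)[C@]21C | intermediate
26 | 9-acetate of 25 | C1CC2=C(C=C1C(=O)OC)[C@@](O)(C(C)C(=O)OC)[C@H](OC(C)=O)[C@H]1[C@@H](C)[C@H]3C[C@H](OC(C)(C)O3)[C@]21C | intermediate
27 | 2-hydroperoxy-2-methoxy-7-ketone | COC(=O)/C1=C/C(=O)[C@@](O)(C(C)C(=O)OC)[C@H](OC(C)=O)[C@H]2[C@@H](C)[C@H]3C[C@H](OC(C)(C)O3)[C@]2(C)C(OC)(OO)CC1 | intermediate
28 | ten-membered 2,7-dione | COC(=O)/C1=C/C(=O)[C@@](O)(C(C)C(=O)OC)[C@H](OC(C)=O)[C@H]2[C@@H](C)[C@H]3C[C@H](OC(C)(C)O3)[C@]2(C)C(=O)CC1 | intermediate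
29 | (7S)-7-hydroxy ester | COC(=O)/C1=C/[C@H](O)[C@@](O)(C(C)C(=O)OC)[C@H](OC(C)=O)[C@H]2[C@@H](C)[C@H]3C[C@H](OC(C)(C)O3)[C@]2(C)C(=O)CC1 | intermediate
30 | 2-oxo 19,7-lactone | COC(=O)/C1=C/[C@@H]2OC(=O)[C@H](C)[C@@]2(O)[C@H](OC(C)=O)[C@H]2[C@@H](C)[C@H]3C[C@H](OC(C)(C)O3)[C@]2(C)C(=O)CC1 | intermediate
31 | (2R)-alcohol | COC(=O)/C1=C/[C@@H]2OC(=O)[C@H](C)[C@@]2(O)[C@H](OC(C)=O)[C@H]2[C@@H](C)[C@H]3C[C@H](OC(C)(C)O3)[C@]2(C)[C@H](O)CC1 | intermediate
32 | 2,8,12,14-tetraol 9-acetate | COC(=O)/C1=C/[C@@H]2OC(=O)[C@H](C)[C@@]2(O)[C@H](OC(C)=O)[C@H]2[C@@H](C)[C@H](O)C[C@H](O)[C@]2(C)[C@H](O)CC1 | intermediate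
33 | CNP0230222.1, methyl (1S,2R,5E,7S,8S,9R,10S,11R,12R,14S,17R)-2,9,12,14-tetraacetoxy-8-hydroxybriar-5-en-19,7-olid-16-oate | COC(=O)/C1=C/[C@@H]2OC(=O)[C@H](C)[C@@]2(O)[C@H](OC(C)=O)[C@H]2[C@@H](C)[C@H](OC(C)=O)C[C@H](OC(C)=O)[C@]2(C)[C@H](OC(C)=O)CC1 | target

## Step count and least certain steps

Total step count: 22. Longest linear sequence: 22 steps (from 1).

**Step 18 (key step).**
- Risk: the alkene lies between the fully substituted C1 and C8, so cycloaddition of ozone may be slow. Oxygen-atom transfer (epoxide formation), attack on C5=C6, or fragmentation of the carbonyl oxide next to the tertiary carbinol may then intervene. After cleavage, transannular aldol closure between C3 and C7 is possible.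
- Fallback: set out from 26 and split the cleavage into two controlled events. Stoichiometric OsO4·TMEDA, hydrogen-bonded to 8α-OH, is delivered to the α face of C2=C7 to give the 2α,7α-diol F1. Glycol cleavage of F1 with Pb(OAc)4 in benzene then returns to the route at 28.

**Step 11.**
- Risk: reductive cleavage of the benzylic C8–O bond in the arene radical anion, because C7 is meta to the methoxy group and carries electron density. Any protonation of the alkoxide makes this easy.
- Fallback: set out from 14, which has no benzylic oxygen. Birch reduction, hydrolysis and conjugation with TsOH in acetone give the conjugated enone F2 (C5=O, C6=C7, H-2 α). Chromium-catalysed allylic oxidation with t-BuOOH at C8, now the γ position of the enone, gives the ene-dione F3, the C6=C7 tautomer of 19. Double deprotonation of F3 (γ-H at C2, α′-H at C9) gives the same bis-enolate as in step 13, so the route is rejoined at 20.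

**Step 14.**
- Risk: loss of site selectivity, that is, oxidative addition at both triflates, because the steric difference between C5 and C8 is the only discriminating element.
- Fallback: set out from 19 and introduce the triflates one after the other. One equivalent of base and PhNTf2 gives the C5 dienyl triflate F4, with the C8 ketone intact. Methoxycarbonylation gives the keto dienoate F5. Kinetic α′-deprotonation at C9 (LDA, −78 °C) and triflation then return to the route at 21.

**Step 19.**
- Risk: poor facial selectivity at C7 if the chelate is not formed, conjugate reduction of the ene-keto ester, and slow or incomplete equilibration at C17.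
- Fallback: set out from 28 and replace the external hydride by a tethered one. Silylation of 8-OH with ClSiHMe2/imidazole gives the hydridosilyl ether F6. Fluoride-catalysed intramolecular hydrosilylation of the C7 ketone, in the rotamer with C6 anti to C9, gives the cyclic 7,8-siloxane F7. HF·pyridine releases 29, where the route is rejoined.

**Step 20.**
- Risk: slow reduction of the neopentyl ketone, masking of C2=O as a transannular hemiketal with 8-OH, or a mismatch between catalyst and ring conformation that erodes the selectivity.
- Fallback: set out from 30 and relay the configuration from C14 instead. Hydrolysis of the acetal gives the 12,14-dihydroxy ketone F8, a β-hydroxy ketone (O14–C14–C1–C2=O). Narasaka–Prasad reduction (Et2BOMe, NaBH4, THF/MeOH, −78 °C) gives the 2,14-syn diol required by the target and returns to the route at 32.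

## Further compounds

F1 | step 18 | 2α,7α-diol of 26 | C1C[C@@]2(O)[C@@](O)(C=C1C(=O)OC)[C@@](O)(C(C)C(=O)OC)[C@H](OC(C)=O)[C@H]1[C@@H](C)[C@H]3C[C@H](OC(C)(C)O3)[C@]21C
F2 | step 11 | conjugated enone (C5=O, C6=C7, H-2 α) | O=C1CC[C@H]2C(=C1)CC[C@H]1[C@@H](C)[C@H]3C[C@H](OC(C)(C)O3)[C@]21C
F3 | step 11 | ene-dione (C5=O, C6=C7, C8=O) | O=C1CC[C@H]2C(=C1)C(=O)C[C@H]1[C@@H](C)[C@H]3C[C@H](OC(C)(C)O3)[C@]21C
F4 | step 14 | C5 dienyl triflate with C8 ketone | C1CC2=C(C=C1OS(=O)(=O)C(F)(F)F)C(=O)C[C@H]1[C@@H](C)[C@H]3C[C@H](OC(C)(C)O3)[C@]21C
F5 | step 14 | keto dienoate | C1CC2=C(C=C1C(=O)OC)C(=O)C[C@H]1[C@@H](C)[C@H]3C[C@H](OC(C)(C)O3)[C@]21C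
F6 | step 19 | 8-O-dimethylsilyl ether of 28 | COC(=O)/C1=C/C(=O)[C@@](O[SiH](C)C)(C(C)C(=O)OC)[C@H](OC(C)=O)[C@H]2[C@@H](C)[C@H]3C[C@H](OC(C)(C)O3)[C@]2(C)C(=O)CC1
F7 | step 19 | cyclic 7,8-O-dimethylsilylene derivative of 29 | COC(=O)/C1=C/[C@@H]2O[Si](C)(C)O[C@]2(C(C)C(=O)OC)[C@H](OC(C)=O)[C@H]2[C@@H](C)[C@H]3C[C@H](OC(C)(C)O3)[C@]2(C)C(=O)CC1
F8 | step 20 | 12,14-dihydroxy-2-ketone | COC(=O)/C1=C/[C@@H]2OC(=O)[C@H](C)[C@@]2(O)[C@H](OC(C)=O)[C@H]2[C@@H](C)[C@H](O)C[C@H](O)[C@]2(C)C(=O)CC1
A1 | alternative 1 | 5,6-seco diene for ring-closing metathesis | C=C[C@@H]1OC(=O)[C@H](C)[C@@]1(O)[C@H](OC(C)=O)[C@H]1[C@@H](C)[C@H](OC(C)=O)C[C@H](OC(C)=O)[C@]1(C)[C@H](OC(C)=O)CCC(=C)C(=O)OC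
A2 | alternative 2 | 14-membered 1,2-epoxy 10-en-12-one | COC(=O)/C1=C/[C@@H]2OC(=O)[C@H](C)[C@@]2(O)[C@H](OC(C)=O)/C=C(C)/C(=O)C[C@H](OC(C)=O)[C@@]2(C)O[C@@H]2CC1
A3 | alternative 3 | 2-vinyl-2-hydroxy-7-acrylate decalin | C=C[C@]1(O)[C@H](/C=C/C(=O)OC)CC[C@H]2[C@@H](C)[C@H]3C[C@H](OC(C)(C)O3)[C@]12C
A4 | alternative 3 | oxy-Cope product, (6E)-cyclodecen-2-one | COC(=O)C1/C=C/CC[C@H]2[C@@H](C)[C@H]3C[C@H](OC(C)(C)O3)[C@]2(C)C(=O)CC1
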